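**Plan**

- Retrosynthesis: cut both ester C–O bonds and the C8–O bond (α-bromo ketone). A retro-ene transform then rejoins C8–C11 and returns H10 to C12, which turns ring A into the carane of (+)-3-carene. Ring B is cut at C4–C5 and C1–C10 (Robinson annulation with (E)-pent-3-en-2-one).
- Forward: ring A is there from the start as the six-membered ring of 3-carene (C5–C10, C14 as its methyl, C11–C13 as the cyclopropane CMe2). Ring B is annulated, C9 is oxidised, and the cyclopropane is opened last to release the isopropenyl group.
- Stereochemistry: C7 from 3-carene; C5 and C4 from the Michael step (anti to the cyclopropane, cis-dimethyl); C10 from a suprafacial hydrogen shift; C8 from axial bromination then SN2 inversion; C9 from equatorial hydride delivery; the side-chain centres from (R)-2-methylbutanoic acid.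
- Enabling feature: on ring A the C7 isopropenyl group (C11–C13), the oxygenated C8 and C9, and the C10–H cis to the C5 methyl are together the product pattern of a homodienyl 1,5-hydrogen shift. Its precursor is a C7–C8–C11 gem-dimethylcyclopropane next to a C9=C10 enol ether, i.e. an oxygenated 2-carene.

Key step: step 8

Remarks on the chemistry: eremophilane numbering is used throughout (decalin C1–C10, C15 on C4, C14 on C5, C11–C13 on C7); β is the face of the C5 methyl group. The target is (4S,5R,7R,8R,9S,10S) with both ester α-carbons (R), as read from the SMILES. (R)-2-Methylbutanoic acid is taken to be commercially available in enantiopure form.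

**Step 1**
Reactants: 1 (+)-3-carene
Product: 3 isocaranol [(1S,3R,4R,6R)-3,7,7-trimethylbicyclo[4.1.0]heptan-4-ol], via isocaranylborane 2 (not isolated)
Conditions: BH3·THF, THF, 0 °C to rt; then NaOH, 30% H2O2, 0 °C to rt
Reagents that add atoms: hydrogen peroxide, OO; borane–THF, B.C1CCOC1 (boron in 2 only)
Why: Hydroboration–oxidation, in which BH3 should add syn from the face opposite the gem-dimethylcyclopropane with boron on the less substituted alkene carbon, and the C–B bond is oxidised with retention.

**Step 2**
Reactants: 3 isocaranol
Product: 4 isocaranone [(1S,3R,6R)-3,7,7-trimethylbicyclo[4.1.0]heptan-4-one]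
Conditions: Dess–Martin periodinane, NaHCO3, CH2Cl2, rt
Reagents that add atoms: none
Why: Dess–Martin oxidation of a secondary alcohol; the α-methyl centre (future C5) need not survive because it is enolised in step 3.

**Step 3**
Reactants: 4 isocaranone; 5 (E)-pent-3-en-2-one
Product: 8 tricyclic enone (8,11-cycloeremophil-1(10)-en-2-one; 4β,5β-dimethyl, cyclopropane on the β face), via Michael adduct diketone 6 (not isolated), via ketol 7 (not isolated)
Conditions: NaH (1.1 equiv), DMSO, rt; then 5, rt to 60 °C
Reagents that add atoms: none
Why: Robinson annulation (Michael addition, aldol condensation), in which the more substituted enolate should add to the enone from the face opposite the cyclopropane (sets C5), the Michael step in DMSO is the one known to give the cis-vicinal dimethyl pair (C4) from 2-methylcyclohexanones and (E)-pent-3-en-2-one, and the methyl ketone then closes ring B on the ring carbonyl with loss of water.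

**Step 4**
Reactants: 8 tricyclic enone; 9 ethylene glycol
Product: 10 ene ketal (2,2-ethylenedioxy-8,11-cycloeremophil-9-ene)
Conditions: p-TsOH·H2O (5 mol %), benzene, reflux, Dean–Stark trap
Reagents that add atoms: none
Why: Acid-catalysed ketalisation of a 1(10)-en-2-one moves the double bond out of conjugation (as in Δ4-3-keto steroid to Δ5-3-ketal), here necessarily to C9=C10 because C5 is quaternary, which protects C2 and places the alkene for oxygenation of C9.

**Step 5**
Reactants: 10 ene ketal
Product: 12 ketal alcohol (2,2-ethylenedioxy-8,11-cyclo-10αH-eremophilan-9α-ol), via alkylborane 11 (not isolated)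
Conditions: BH3·THF, THF, 0 °C to rt; then NaOH, 30% H2O2, 0 °C to rt
Reagents that add atoms: hydrogen peroxide, OO; borane–THF, B.C1CCOC1 (boron in 11 only)
Why: Hydroboration–oxidation should put boron, then hydroxyl, on the less substituted C9 from the α face opposite the cyclopropane and the C5 methyl (the cyclopropane of 2-carene is known to survive hydroboration); the C9 and C10 configurations formed here are erased in steps 6 and 7.

**Step 6**
Reactants: 12 ketal alcohol
Product: 13 cyclopropyl ketone (2,2-ethylenedioxy-8,11-cyclo-10αH-eremophilan-9-one)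
Conditions: Dess–Martin periodinane, NaHCO3, CH2Cl2, rt
Reagents that add atoms: none
Why: Dess–Martin oxidation of a secondary cyclopropylcarbinol to the ketone under buffered conditions that the dioxolane tolerates.

**Step 7**
Reactants: 13 cyclopropyl ketone
Product: 14 silyl enol ether (9-(tert-butyldimethylsilyloxy)-2,2-ethylenedioxy-8,11-cycloeremophil-9-ene)
Conditions: TBSOTf, Et3N, CH2Cl2, 0 °C
Reagents that add atoms: tert-butyldimethylsilyl triflate, CC(C)(C)[Si](C)(C)OS(=O)(=O)C(F)(F)F
Why: Soft enolisation and O-silylation, in which C10–H is the only enolisable position (an enol ether towards the cyclopropane carbon C8 would be an alkylidenecyclopropane), so the C9=C10 enol ether should form regiospecifically from either C10 epimer.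

**Step 8**
Reactants: 14 silyl enol ether
Product: 15 ring-opened silyl enol ether (9-(tert-butyldimethylsilyloxy)-2,2-ethylenedioxy-10βH-eremophila-8,11-diene)
Conditions: mesitylene (degassed, 0.02 M), Et3N (5 mol %), base-washed sealed tube, 200 °C
Reagents that add atoms: none
Why: On heating, the endo methyl group on C11, held over the C9=C10 enol ether on the β face, should pass one hydrogen to C10 through a six-centre boat-like transition state while the C8–C11 σ bond breaks and the π bonds move to C8=C9 and C11=C12 (concerted homodienyl [1,5]-hydrogen shift, a retro-ene reaction). The closest known reactions are the thermal isomerisation of 2-carene to trans-isolimonene and the 1,5-hydrogen shift of cis-2-alkyl-1-(siloxyvinyl)cyclopropanes; 14 is a 2-carene that carries the silyloxy group and ring B on the alkene. No ring is closed; the three-membered ring is opened, and C7 keeps its configuration because none of its bonds is broken. The one new stereocentre, C10, is set by suprafacial delivery of hydrogen from the cyclopropane face, i.e. cis to the C5 methyl group, which gives the cis ring fusion whatever the C10 configuration of 13 was. The step needs cleavage of C8–C11 in preference to C7–C8 (hydrogen from C6, which would expand ring A) and in preference to the vinylcyclopropane–cyclopentene rearrangement; the fixed cisoid arrangement of the endo methyl and the enol ether in the bicyclo[4.1.0]heptene, the same as in 2-carene, should secure the first and the moderate temperature the second. The shift also moves the enol ether from C9=C10 to C8=C9 without base or oxidant, so that C8 is marked for functionalisation in the presence of the new isopropenyl group.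

**Step 9**
Reactants: 15 ring-opened silyl enol ether
Product: 16 bromo ketone (8β-bromo-2,2-ethylenedioxy-10βH-eremophil-11-en-9-one)
Conditions: NBS (1.0 equiv), NaHCO3, THF, −78 °C
Reagents that add atoms: N-bromosuccinimide, O=C1CCC(=O)N1Br
Why: Electrophilic bromination of a silyl enol ether, much faster than attack on the 1,1-disubstituted alkene; bromine should enter C8 axially on the β face (chair-like transition state, α face screened by the axial C5–C4 bond) to give the axial 8β-bromide.

**Step 10**
Reactants: 16 bromo ketone; 17 (R)-2-methylbutanoic acid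
Product: 18 keto ester (2,2-ethylenedioxy-8α-[(R)-2-methylbutanoyloxy]-10βH-eremophil-11-en-9-one)
Conditions: 17 (1.5 equiv), Cs2CO3 (0.75 equiv), DMF, 0 °C to rt
Reagents that add atoms: none
Why: SN2 displacement of an α-bromo ketone by a caesium carboxylate with inversion should put the ester oxygen on the α face (equatorial, trans to the isopropenyl group), the face that direct oxidation of the enol ether would not be expected to reach.

**Step 11**
Reactants: 18 keto ester
Product: 19 hydroxy ester (2,2-ethylenedioxy-8α-[(R)-2-methylbutanoyloxy]-10βH-eremophil-11-en-9α-ol)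
Conditions: L-Selectride, THF, −78 °C; aq. NH4Cl
Reagents that add atoms: none
Why: Ketone reduction with a bulky hydride, in which equatorial attack from the β face (the α face is blocked by the syn-axial C5–C4 bond) should give the axial 9α-alcohol cis to the C8 ester; a 1,2-acyl shift between O8 and O9 would not matter because both oxygens carry the same acyl group in the target.

**Step 12**
Reactants: 19 hydroxy ester; 17 (R)-2-methylbutanoic acid
Product: 20 diester ketal (2,2-ethylenedioxy-8α,9α-bis[(R)-2-methylbutanoyloxy]-10βH-eremophil-11-ene)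
Conditions: DCC, DMAP (cat.), CH2Cl2, 0 °C to rt
Reagents that add atoms: none
Why: Steglich esterification of the remaining secondary hydroxyl with the same acid, conditions under which an α-alkyl stereocentre of the acid is not expected to epimerise.

**Step 13**
Reactants: 20 diester ketal
Product: 21 target, 8α,9α-bis[(R)-2-methylbutanoyloxy]-10βH-eremophil-11-en-2-one (CNP0248369.1)
Conditions: PPTS, acetone/H2O (10:1), 50 °C
Reagents that add atoms: water, O
Why: Acid hydrolysis of the dioxolane under conditions mild enough for the two esters and the isopropenyl group.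

**Compound list**

1 | (+)-3-carene, (1S,6R)-3,7,7-trimethylbicyclo[4.1.0]hept-3-ene | CC1=CC[C@@H]2[C@H](C1)C2(C)C | starting material
2 | isocaranylborane, (1S,3R,4R,6R)-caran-4-ylborane | C[C@@H]1C[C@H]2[C@@H](C[C@H]1B)C2(C)C | intermediate
3 | isocaranol, (1S,3R,4R,6R)-3,7,7-trimethylbicyclo[4.1.0]heptan-4-ol | C[C@@H]1C[C@H]2[C@@H](C[C@H]1O)C2(C)C | intermediate
4 | isocaranone, (1S,3R,6R)-3,7,7-trimethylbicyclo[4.1.0]heptan-4-one | C[C@@H]1C[C@H]2[C@@H](CC1=O)C2(C)C | intermediate
5 | (E)-pent-3-en-2-one | C/C=C/C(C)=O | starting material
6 | Michael adduct diketone (isocaranone with a 4-oxopentan-2-yl group on the methyl-bearing α-carbon, anti to the cyclopropane) | CC(=O)C[C@H](C)[C@@]1(C)C[C@H]2[C@@H](CC1=O)C2(C)C | intermediate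
7 | ketol (10β-hydroxy-8,11-cycloeremophilan-2-one) | O=C1C[C@]2(O)C[C@@H]3[C@@H](C3(C)C)C[C@]2(C)[C@@H](C)C1 | intermediate
8 | tricyclic enone, 8,11-cycloeremophil-1(10)-en-2-one (4β,5β-dimethyl; cyclopropane β) | O=C1C=C2C[C@@H]3[C@@H](C3(C)C)C[C@]2(C)[C@@H](C)C1 | intermediate
9 | ethylene glycol | OCCO | starting material
10 | ene ketal, 2,2-ethylenedioxy-8,11-cycloeremophil-9-ene | C[C@H]1CC2(OCCO2)CC3=C[C@@H]4[C@@H](C4(C)C)C[C@]13C | intermediate
11 | alkylborane (9α-boryl, 10α-H) from 10 | C[C@H]1CC2(OCCO2)C[C@H]3[C@H](B)[C@@H]4[C@@H](C4(C)C)C[C@]13C | intermediate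
12 | ketal alcohol, 2,2-ethylenedioxy-8,11-cyclo-10αH-eremophilan-9α-ol | C[C@H]1CC2(OCCO2)C[C@H]3[C@H](O)[C@@H]4[C@@H](C4(C)C)C[C@]13C | intermediate
13 | cyclopropyl ketone, 2,2-ethylenedioxy-8,11-cyclo-10αH-eremophilan-9-one | C[C@H]1CC2(OCCO2)C[C@H]3C(=O)[C@@H]4[C@@H](C4(C)C)C[C@]13C | intermediate
14 | silyl enol ether, 9-(tert-butyldimethylsilyloxy)-2,2-ethylenedioxy-8,11-cycloeremophil-9-ene | C[C@H]1CC2(OCCO2)CC3=C(O[Si](C)(C)C(C)(C)C)[C@@H]4[C@@H](C4(C)C)C[C@]13C | intermediate
15 | ring-opened silyl enol ether, 9-(tert-butyldimethylsilyloxy)-2,2-ethylenedioxy-10βH-eremophila-8,11-diene | C[C@H]1CC2(OCCO2)C[C@@H]3C(O[Si](C)(C)C(C)(C)C)=C[C@@H](C(C)=C)C[C@]13C | intermediate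
16 | bromo ketone, 8β-bromo-2,2-ethylenedioxy-10βH-eremophil-11-en-9-one | C[C@H]1CC2(OCCO2)C[C@@H]3C(=O)[C@@H](Br)[C@@H](C(C)=C)C[C@]13C | intermediate
17 | (R)-2-methylbutanoic acid | CC[C@@H](C)C(=O)O | starting material
18 | keto ester, 2,2-ethylenedioxy-8α-[(R)-2-methylbutanoyloxy]-10βH-eremophil-11-en-9-one | C[C@H]1CC2(OCCO2)C[C@@H]3C(=O)[C@H](OC(=O)[C@H](C)CC)[C@@H](C(C)=C)C[C@]13C | intermediate
19 | hydroxy ester, 2,2-ethylenedioxy-8α-[(R)-2-methylbutanoyloxy]-10βH-eremophil-11-en-9α-ol | C[C@H]1CC2(OCCO2)C[C@@H]3[C@H](O)[C@H](OC(=O)[C@H](C)CC)[C@@H](C(C)=C)C[C@]13C | intermediate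
20 | diester ketal, 2,2-ethylenedioxy-8α,9α-bis[(R)-2-methylbutanoyloxy]-10βH-eremophil-11-ene | C[C@H]1CC2(OCCO2)C[C@@H]3[C@H](OC(=O)[C@H](C)CC)[C@H](OC(=O)[C@H](C)CC)[C@@H](C(C)=C)C[C@]13C | intermediate
21 | target CNP0248369.1, (4S,5R,7R,8R,9S,10S)-8,9-bis[(R)-2-methylbutanoyloxy]eremophil-11-en-2-one | C=C(C)[C@H]1C[C@@]2(C)[C@H](CC(=O)C[C@@H]2C)[C@H](OC(=O)[C@H](C)CC)[C@@H]1OC(=O)[C@H](C)CC | target

**Totals**

Total step count: 13. Longest linear sequence: 13 steps (1 to 21).

**Steps most likely to fail, with fallbacks**

Step 8 (key step). The silyl enol ether may lose its silyl group before the shift, or the competing shift of a C6 hydrogen with cleavage of C7–C8 may expand ring A. The fallback sets out from 13 and opens the cyclopropane ionically. Treatment of 13 with 48% HBr in AcOH should add HBr across C8–C11 (homoconjugate addition to the cyclopropyl ketone), remove the ketal and let C10 settle in the cis-fused form, giving the bromo diketone F1. Heating F1 in 2,4,6-collidine should remove HBr without forming an enolate that could re-close the ring, giving the isopropenyl diketone F2 (any isopropylidene isomer is separated). The unhindered C2 ketone is re-ketalised selectively (ethylene glycol, PPTS, benzene, reflux) to the keto ketal F3. Kinetic enolisation at the C8 methylene, not at the tertiary C10 (LDA, THF, −78 °C; TBSCl, HMPA), then gives 15, where the route is rejoined.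

Step 4. The vinylcyclopropane formed on double-bond migration may be opened or isomerised by the acid, or migration may stay incomplete. The fallback sets out from 8 and brings in the C9 oxygen before any ketal is made. TBSOTf/Et3N should give the extended dienol silyl ether F4. Buffered mCPBA (vinylogous Rubottom oxidation at the C9=C10 end, α face) and work-up should give the γ-hydroxy enone F5. Dess–Martin oxidation gives the enedione F6, and Zn/AcOH reduces the doubly activated alkene to the saturated dione F7 (cis-fused at the epimerisable C10). Aprotic ketalisation of the unhindered C2 ketone (1,2-bis(trimethylsilyloxy)ethane, TMSOTf cat., CH2Cl2, −78 °C) gives the keto ketal F8, the C10 epimer of 13. Silylation under the conditions of step 7 converts F8 into 14, where the route is rejoined.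

Step 10. Elimination of HBr towards C7, substitution with rearrangement through the enol, or a wrong facial course in step 9 would each spoil the C8 ester. The fallback sets out from 15 and replaces halogenation–displacement by oxygenation–inversion. Rubottom oxidation with dimethyldioxirane (acetone, −40 °C; dilute acid work-up) should give the hydroxy ketone F9, with the hydroxyl on the β face for the same reasons as the bromine. A Mitsunobu esterification with 17 (PPh3, DIAD, THF) inverts C8 and gives 18, where the route is rejoined. If the oxidant were to enter from the α face instead, plain Steglich acylation of the resulting 8α-alcohol with 17 would give 18 as well.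

**Further compounds**

F1 | step 8 | bromo diketone, 11-bromo-10βH-eremophilane-2,9-dione | C[C@H]1CC(=O)C[C@@H]2C(=O)C[C@@H](C(C)(C)Br)C[C@]12C
F2 | step 8 | isopropenyl diketone, 10βH-eremophil-11-ene-2,9-dione | C[C@H]1CC(=O)C[C@@H]2C(=O)C[C@@H](C(C)=C)C[C@]12C
F3 | step 8 | keto ketal, 2,2-ethylenedioxy-10βH-eremophil-11-en-9-one | C[C@H]1CC2(OCCO2)C[C@@H]3C(=O)C[C@@H](C(C)=C)C[C@]13C
F4 | step 4 | dienol silyl ether, 2-(tert-butyldimethylsilyloxy)-8,11-cycloeremophila-1,9-diene | CC(C)(C)[Si](C)(C)OC1=CC2=C[C@@H]3[C@@H](C3(C)C)C[C@]2(C)[C@@H](C)C1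
F5 | step 4 | γ-hydroxy enone, 9α-hydroxy-8,11-cycloeremophil-1(10)-en-2-one | O=C1C=C2[C@H](O)[C@@H]3[C@@H](C3(C)C)C[C@]2(C)[C@@H](C)C1
F6 | step 4 | enedione, 8,11-cycloeremophil-1(10)-ene-2,9-dione | O=C1C=C2C(=O)[C@@H]3[C@@H](C3(C)C)C[C@]2(C)[C@@H](C)C1
F7 | step 4 | saturated dione, 8,11-cyclo-10βH-eremophilane-2,9-dione | C[C@H]1CC(=O)C[C@@H]2C(=O)[C@@H]3[C@@H](C3(C)C)C[C@]12C
F8 | step 4 | keto ketal, 2,2-ethylenedioxy-8,11-cyclo-10βH-eremophilan-9-one | C[C@H]1CC2(OCCO2)C[C@@H]3C(=O)[C@@H]4[C@@H](C4(C)C)C[C@]13C
F9 | step 10 | hydroxy ketone, 2,2-ethylenedioxy-8β-hydroxy-10βH-eremophil-11-en-9-one | C[C@H]1CC2(OCCO2)C[C@@H]3C(=O)[C@@H](O)[C@@H](C(C)=C)C[C@]13C
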